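Its constants are invented; the run is a simulation.

I began at the exit.

| flask | solid substrate | time | remark | temperature |
|---|---|---|---|---|
| noon | 0.50 M | 8.0 min | at 35 °C until 6.0 min, from then on at 60 °C |  |
| winter | 0.50 M | 8.0 min |  | 35 °C |
| dawn | 0.50 M | 8.0 min |  | 60 °C |

    starting material ⇌ intermediate A (K1 = 0.681, k1 = 0.0321 s⁻¹, Ea1 = 90.0 kJ mol⁻¹, ΔH1 = 14.0 kJ mol⁻¹)
    intermediate A → intermediate B (k2 = 0.0336 s⁻¹, Ea2 = 73.0 kJ mol⁻¹)
    intermediate A → intermediate C (k3 = 0.0123 s⁻¹, Ea3 = 80.0 kJ mol⁻¹)
    intermediate A → product (k4 = 0.0225 s⁻¹, Ea4 = 74.0 kJ mol⁻¹)
    intermediate B ⇌ intermediate C (K5 = 0.79, k5 = 0.0432 s⁻¹, Ea5 = 94.0 kJ mol⁻¹, ΔH5 = −35.0 kJ mol⁻¹)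
    solid substrate ⇌ starting material, rate k6*(cs6 - [starting material]) while solid is left; crystals form when [starting material] > cs6 (cs6 = 0.095 M, k6 = 0.0349 s⁻¹)
    (constants at 35 °C)

- given per volume of solution although it is solid: solid substrate
- constants are those at 35 °C; use the activation energies and enthalpies for any other temperature
- at the start none of the solid substrate is in solution
- what has only dissolved of solid substrate counts as not reacted

- the best flask by amount of product, in percent of the solid substrate charged; "all alike" if 1.5 percentage points covers them all (noon / winter / dawn / all alike)
- amount of product at the end, in percent of the solid substrate charged, noon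
- amount of product at the end, in percent of the solid substrate charged, winter
- amount of product at the end, in percent of the solid substrate charged, dawn

The arrows out of intermediate A end in intermediate B, intermediate C and product, and none of these has an arrow back to intermediate A. So I carried one number: the rate constant to product over the sum of the constants leaving intermediate A, 32.9% at 35 °C. This product share, the selectivity, was what a finished flask would hold as product.

The path to intermediate B speeds up by a factor of 8.5 on going to 60 °C. That factor, raised to the ratio of activation energies, gave the other steps. That gave the hot share:

hot share = 32.2%

That was lower than the cool share. Then I asked how fast winter got there. While solid lay in the flask, I balanced dissolving against the drain through intermediate A: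

constant of the drain from starting material = 1.14 min⁻¹
starting material = 12.3% of the charge
intermediate A = 3.42% of the charge
pool of the two = 15.7%
flow = 0.140 min⁻¹ of the charge
solid lasts = 7.13 min

Once the solid had gone, the pool drained at 0.892 min⁻¹. That gave winter 30.5%.

The weak link was the flow from the first second. The liquid started empty, so dissolving began at 0.398 min⁻¹, faster than the flow. The level rose over about 0.309 min, which gave a head start:

head start = 7.96% of the charge
solid lasts = 6.56 min
winter = 31.5%

For the hot flasks I held the dissolution constant. At 60 °C the constants leaving intermediate A summed to 36.6 min⁻¹. Starting material went forward at 26.9 min⁻¹ and came back at 26.2 min⁻¹. The drain constant became 15.7 min⁻¹ and the flow 0.351 min⁻¹.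

By this reckoning dawn dissolved its charge in about 2.85 min, well inside its time, and I put it at 32.2%.

By my reckoning noon changed temperature with 7.88% of the charge still solid, which needed about 0.225 min more. What had passed before the change took the cool share, and the rest took the hot one:

noon = 32.7%

My spread was 1.2 percentage points, less than the margin, so I committed to all alike.

The forecast gave 32.7% for noon, 31.8% for winter and 32.2% for dawn, with all alike as the verdict, holding that “the yields sit within about 1 point of each other”. My winter number was lower than its winter number.

The flasks gave 32.7% at noon, 31.7% in winter and 32.2% at dawn, so the verdict was all alike. Winter still held 2.66% starting material and 0.864% intermediate A at 8.00 min. The product share of what had passed those two came to 31.7%. A neighbour of winter, charged with 0.85 M, ended with 36% of its charge still solid or dissolved and 2.01% as intermediate A. The product share of the remainder came to 20.4%, and that neighbour held 20.4% product.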